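**Retrosynthetic overview**
- Target 6 (free acid) comes from its tris(tributylammonium) salt 5 by proton-for-cation exchange.
- 5 comes from quercetin 3-O-acetate 3 by forming three S–O bonds (SO3 transfer to the 7-, 3'- and 4'-OH; the hydrogen-bonded 5-OH is left).
- 3 comes from quercetin 1 by the key disconnection, the acyl C–O bond at O3, made directly on unprotected quercetin by a zinc-chelate-directed acetylation.
- No ring is formed: the complete flavone A/C/B skeleton is bought in quercetin.

Assumption: the target has no stereocentre (it is achiral), so there is no enantiomer to control; the free sulfuric acid monoester form drawn is taken as the final product.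

**Step 1**
Reactants: 1 quercetin
Product: 3 quercetin 3-O-acetate, via zinc flavonolate chelate 2 (not isolated)
Conditions: Ac2O (1.05 equiv), Zn(OTf)2 (5 mol%), 1,4,7-trimethyl-1,4,7-triazacyclononane (6 mol%), 2,6-lutidine (1.2 equiv), THF, 0 °C, Ar
Reagents that add atoms: acetic anhydride, CC(=O)OC(C)=O
Why: Proposed new method: chelation-gated site-selective O-acetylation, in which the cationic face-capped [Zn(Me3TACN)]2+ fragment (one anionic and two neutral cis sites) binds quercetin at its 3-oxido-4-keto site (the first metal-binding site of flavonols in non-basic media) and acidifies only that OH enough for 2,6-lutidine to remove it, while the free 7-, 3'-, 4'-phenols and the hydrogen-bonded 5-OH stay neutral and are inert to Ac2O at 0 °C without a nucleophilic catalyst; Ac2O held at the third cis site then undergoes coordination–insertion at the Zn–O3 bond, the no-longer-chelating 3-acetate is released and the zinc acetate is reprotonated by the next quercetin; the closest known reaction types are Lewis-acid (tin- or copper-type) chelation-directed monoacylation of 1,2-diols and zinc-alkoxide coordination–insertion acyl transfer.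

**Step 2**
Reactants: 3 quercetin 3-O-acetate
Product: 5 tris(tributylammonium) salt of the target, via tris(pyridinium) trisulfate salt 4 (not isolated)
Conditions: SO3·pyridine (9 equiv), DMF, 0 → 40 °C; then H2O (0 °C), Bu3N (to pH 6); Sephadex LH-20 (MeOH)
Reagents that add atoms: sulfur trioxide–pyridine complex, O=S(=O)([O-])[n+]1ccccc1; tributylamine, CCCCN(CCCC)CCCC
Why: O-sulfation of phenols with an amine–SO3 complex, in which the three free phenols (7, 3', 4') attack SO3 while the 5-OH, locked in a strong hydrogen bond to C4=O, is left under these mild conditions (the same bias that leaves 5-OH free in polysulfated quercetins); base-free DMF spares the enol acetate, and the lipophilic tributylammonium ion pair allows purification.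

**Step 3**
Reactants: 5 tris(tributylammonium) salt of the target
Product: 6 target (free acid)
Conditions: Dowex 50WX8 (H+ form), H2O, 0 °C; freeze-dry at once
Reagents that add atoms: none
Why: Cation exchange on a strong-acid resin (salt metathesis) swaps each tributylammonium ion for a proton without touching the skeleton, and is run cold and dilute because the free acid catalyses its own hydrolysis.

**Compound list**
1 | quercetin, 2-(3,4-dihydroxyphenyl)-3,5,7-trihydroxy-4H-chromen-4-one | O=c1c(O)c(-c2ccc(O)c(O)c2)oc2cc(O)cc(O)c12 | starting material
2 | [Zn(Me3TACN)(quercetin-3-olato-κO3,κO4)] triflate; zinc bound to O3 and chelated by the C4 carbonyl, triamine ligand and triflate written as separate components | CN1CCN(C)CCN(C)CC1.O=c1c(O[Zn+])c(-c2ccc(O)c(O)c2)oc2cc(O)cc(O)c12.[O-]S(=O)(=O)C(F)(F)F | intermediate (not isolated)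
3 | quercetin 3-O-acetate, 2-(3,4-dihydroxyphenyl)-5,7-dihydroxy-4-oxo-4H-chromen-3-yl acetate | CC(=O)Oc1c(-c2ccc(O)c(O)c2)oc2cc(O)cc(O)c2c1=O | intermediate
4 | tris(pyridinium) salt of the target | CC(=O)Oc1c(-c2ccc(OS(=O)(=O)[O-])c(OS(=O)(=O)[O-])c2)oc2cc(OS(=O)(=O)[O-])cc(O)c2c1=O.c1cc[nH+]cc1.c1cc[nH+]cc1.c1cc[nH+]cc1 | intermediate (not isolated)
5 | tris(tributylammonium) salt of the target | CC(=O)Oc1c(-c2ccc(OS(=O)(=O)[O-])c(OS(=O)(=O)[O-])c2)oc2cc(OS(=O)(=O)[O-])cc(O)c2c1=O.CCCC[NH+](CCCC)CCCC.CCCC[NH+](CCCC)CCCC.CCCC[NH+](CCCC)CCCC | intermediate
6 | target, free acid (achiral) | CC(=O)Oc1c(-c2ccc(OS(=O)(=O)O)c(OS(=O)(=O)O)c2)oc2cc(OS(=O)(=O)O)cc(O)c2c1=O | target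

**Step count and risk**
Total steps: 3. Longest linear sequence: 3.

The three steps most likely to fail (in order of risk):

1. Step 1 (the proposed new acetylation). Possible failures are acetylation at the catechol or at O7, over-acetylation to the 3,5-diacetate once the product's 5-hydroxy-4-keto site binds zinc, or a zinc-bound O3 too stabilised to attack Ac2O. The fallback uses known chemistry; it sets out from 1 and comes back at 3. Quercetin 1 is heated with dichlorodiphenylmethane (diphenyl ether, 175 °C) to give 3',4'-O-(diphenylmethylene)quercetin F1. The most acidic remaining phenol is benzylated (BnBr 1.1 equiv, K2CO3, DMF, rt) to give 7-O-benzyl-3',4'-O-(diphenylmethylene)quercetin F2. The 3-OH is then acetylated in preference to the chelated 5-OH (Ac2O 1.1 equiv, pyridine, 0 °C) to give 3-O-acetyl-7-O-benzyl-3',4'-O-(diphenylmethylene)quercetin F3. Hydrogenolysis (H2, Pd(OH)2/C, THF/EtOAc) removes the benzyl ether and the ketal together and returns to 3.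

2. Step 2 (trisulfation). Possible failures are incomplete sulfation of the 3'-OH next to the 4'-sulfate, or loss or scrambling of the 3-acetate. The fallback sets out from 3 and comes back at 5. It replaces SO3 transfer by a dehydrative coupling: tributylammonium hydrogensulfate activated by N,N'-dicyclohexylcarbodiimide (10 equiv each, DMF, 0–4 °C, several days), where the phenols attack the carbodiimide-activated sulfate. This gives 5 directly after filtration of the urea and Sephadex LH-20, and makes no new compound (F0).

3. Step 3 (liberation of the free acid). The possible failure is hydrolysis of the sulfate or acetate groups, catalysed by the acid itself, during aqueous exchange and drying. The fallback sets out from 3 and comes back at 6, bypassing the salt. Compound 3 is sulfated with the sulfur trioxide–DMF complex (3.6 equiv, dry DMF, 0 °C → rt), which delivers the sulfuric acid monoesters directly. The free acid 6 is precipitated with dry Et2O/CH2Cl2 under argon and never meets water. This makes no new compound (F0).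

**Further compounds**
F1 | step 1 | 3',4'-O-(diphenylmethylene)quercetin, 2-(2,2-diphenyl-1,3-benzodioxol-5-yl)-3,5,7-trihydroxy-4H-chromen-4-one | O=c1c(O)c(-c2ccc3OC(c4ccccc4)(c4ccccc4)Oc3c2)oc2cc(O)cc(O)c12
F2 | step 1 | 7-O-benzyl-3',4'-O-(diphenylmethylene)quercetin | O=c1c(O)c(-c2ccc3OC(c4ccccc4)(c4ccccc4)Oc3c2)oc2cc(OCc3ccccc3)cc(O)c12
F3 | step 1 | 3-O-acetyl-7-O-benzyl-3',4'-O-(diphenylmethylene)quercetin | CC(=O)Oc1c(-c2ccc3OC(c4ccccc4)(c4ccccc4)Oc3c2)oc2cc(OCc3ccccc3)cc(O)c2c1=O
F0 | step 2 | none | none
F0 | step 3 | none | none
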